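The vessel is closed and isothermal. In it, substrate becomes target and target becomes over-reaction product, so I follow both as fractions of the substrate charge.

in all of them: substrate 0.86 M

|  | coupling partner | free catalyst | remark | time |
|---|---|---|---|---|
| dawn | 0.86 M | 8.9 mM | run made earlier |  |
| autumn | 0.86 M | 22 mM | run made earlier |  |
| dusk | 0.86 M | 32 mM | run made earlier |  |
| red | 0.860 M | 10 mM |  | 8.0 h |
| blue | 0.860 M | 20 mM |  | 8.0 h |
| amber | 0.860 M | 40 mM |  | 8.0 h |

- dawn (time / h: target / %, substrate / %): 0.333: 3.4, 97.3; 0.667: 5.0, 94.1; 1.00: 7.0, 90.6; 2.00: 10.4, 81.8; 4.00: 13.9, 65.8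
- autumn (time / h: target / %, substrate / %): 0.333: 6.5, 91.7; 0.667: 13.0, 83.5; 1.00: 16.3, 77.1; 2.00: 25.4, 59.2; 4.00: 26.1, 32.3
- dusk (time / h: target / %, substrate / %): 0.333: 8.6, 88.6; 0.667: 17.0, 77.0; 1.00: 23.4, 68.8; 2.00: 32.6, 45.9; 4.00: 29.7, 17.6

(standard deviation of a reading: 0.5 percentage points)

- [target] at the end for red, blue, amber, in this order
- the shape of the row from first to last (falls all the way / rises all the way / falls, then rises / rises, then falls / hardly changes)

- the numbers in the tables scatter with a standard deviation of 0.5 percentage points
- steps that have been proposed: substrate + free catalyst <-> catalyst intermediate A; coupling partner + catalyst intermediate B -> catalyst intermediate C; catalyst intermediate A -> catalyst intermediate B; target -> over-reaction product; catalyst intermediate D <-> free catalyst + target; catalyst intermediate C -> by-product + catalyst intermediate D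
- "hardly changes" means that all values lie within two and a half points (for a concentration: within two and a half percent of the largest)

1. Target life. In the dusk run, substrate plus target falls by 31 percentage points between 2.00 h and 4.00 h. The catalyst charge is 3.72 % of the substrate charge, so I neglect what the catalyst holds. Dividing that fall by the interval and the mean target fraction gives the target loss constant, the first-order rate of over-reaction, 0.501 h⁻¹. The target life is therefore 2.00 h.

2. Substrate life. I treat substrate as pseudo-first-order and scale its life inversely with catalyst from the nearest run. This gives 8.51 h for red, 3.89 h for blue and 1.84 h for amber.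

3. Ratio. In red, substrate life exceeds target life, so target is lost while substrate still feeds it. In amber, substrate life is shorter, and my reckoning leaves 1.29 % of the substrate at 8.0 h.

4. My row. The consecutive first-order solution gives target fractions of 11.4 %, 11.6 % and 6.71 %. My red and blue values differ by less than the scatter of a reading.

5. Forecast. It gives 0.112 M, 0.116 M and 0.065 M, shaped rises, then falls: “Red and blue are nearly equal, so the rise is slight and uncertain.” My red value, as a concentration 0.0982 M, is lower than its figure.

    substrate + free catalyst ⇌ catalyst intermediate A (K = 0.470 M⁻¹, k = 0.00804 M⁻¹ s⁻¹)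
    coupling partner + catalyst intermediate B → catalyst intermediate C (k = 0.0506 M⁻¹ s⁻¹)
    catalyst intermediate A → catalyst intermediate B (k = 0.656 s⁻¹)
    target → over-reaction product (k = 1.33 × 10⁻⁴ s⁻¹)
    catalyst intermediate D ⇌ free catalyst + target (K = 1.00 M, k = 0.00470 s⁻¹)
    catalyst intermediate C → by-product + catalyst intermediate D (k = 0.239 s⁻¹)

The flasks give 0.119 M, 0.122 M and 0.0665 M, with the shape rises, then falls. At 8.0 h, the red flask still holds 35.5 % of its substrate and the blue flask 9.04 %. In the blue flask, target stands at 25.2 % after 4.00 h and 14.2 % after 8.00 h. The mean of these two values, multiplied by 0.501 h⁻¹ and by the interval, estimates the new over-reaction product at 39.5 % of the charge. The blue flask's over-reaction product rises by 39 points.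

Readings and results come from a simulation with made-up constants; scatter was added.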